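## The problem

1. The target 15 is a flavonol: benzene ring A is fused through the C4a–C8a bond to the 4-pyranone ring C, which carries a hydroxyl group on C3 and the catechol ring B on C2.
2. It has no stereocentre, so nothing needs spatial control and nothing can exert it.
3. The difficulty is the placement and differentiation of oxygen: ring A is fully substituted, with oxygen on C5, C6, C7 and C8 in unbroken sequence, methylated on O6 and O8 and free on O5 and O7.
4. Substitution chemistry on a phloroglucinol does not tell these four neighbours apart, so the pattern has to be written in by the way ring A is made.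
5. The free compound is fragile: the catechol and the 5,7-dihydroxy-6,8-dimethoxyarene oxidise easily to quinones, ring C opens in hot hydroxide, and the 6-methoxy group next to the chelated 5-hydroxyl is exposed to strong Lewis acids. The phenols therefore stay masked until the end and the last steps must be mild and non-oxidative.
6. The only stereocentre that appears in the route is C4 of the cyclobutenones 9 and 10; it is racemic, directs nothing, and becomes the aromatic carbon C8.
7. The enabling feature is that C5–C8 with their four oxygens map atom for atom onto a squaric ester, and that they lie beside the C4a=C8a double bond of ring C. In a monocyclic 4-pyranone that bond is an ordinary C5=C6 bond with a hydrogen on C5, so a cyclobutenone attached at C6 can open and close again onto C5 to give ring A with every oxygen in place.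

## Retrosynthesis

**15 from 14 (three O–isopropyl bonds).** The hydroxyl groups on C3, C3' and C4' are masked as isopropyl ethers. Benzyl ethers, the obvious choice, would not survive the thiolate used one step earlier, because a benzylic carbon is attacked faster than a methyl carbon; a secondary alkyl ether resists that attack. The forward step must cleave three secondary ethers in the presence of two aryl methyl ethers without oxidant, which BCl3 at low temperature does by ionising the isopropyl group.

**14 from 13 (O7–CH3).** The ring construction delivers O7 as a methyl ether, since it stems from an ester oxygen of dimethyl squarate 7. Differentiating the two ester oxygens of 7 beforehand was weighed and set aside: an organometallic reagent would not distinguish the two carbonyl groups of such an unsymmetrical diester, and the wrong adduct puts the odd group on O6. In 13 the 7-methoxy group is distinct on three counts: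
- It is the only one whose phenoxide is conjugated with the C4 carbonyl (C7 is para to C4a).
- It is the crowded middle member of three adjacent methoxy groups.
- It is meta to the 5-phenoxide that forms under basic conditions, whereas O6 and O8 are ortho and para to it.

The forward step is therefore a nucleophilic demethylation, and it asks for selectivity among three methyl ethers.

**13 from 10 (C5–C4a, ring A).** This is the key cut. Breaking the C5–C4a bond and returning the phenol to a ketene unfolds ring A into the 4-pyranonyl cyclobutenone 10. The neighbouring cuts through ring C (aroylation or chalcone routes) would all require a ready-made pentaoxygenated benzene, which is the hard part of the molecule. This cut instead makes the hexasubstituted ring from a four-carbon unit and two carbons of a simple pyranone. The forward reaction must open the four-membered ring with the pyranone turned inward (through ketene 11), close the six-membered ring onto the only free carbon next to the point of attachment (dienone 12), and tautomerise.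

**10 from 9 (O8–CH3), and 9 from 6 and 7 (C8–C8a).** The 4-methoxy group is the future 8-methoxy group and is installed by methylating the tertiary alcohol 9. Cutting the bond between the carbinol carbon and the pyranone gives dimethyl squarate 7 and the C6-metalated pyranone 8, made from 6 by deprotonation. The forward step needs metalation at C6 rather than C5 and a single 1,2-addition to one of the two equivalent carbonyl groups of 7.

**6 from 2 and 4 (C2–C1').** The aryl–pyranone bond is cut to the pyranone 2 and the aryl bromide 4. This is preferred over building the pyranone ring around the aryl group, because the C–H of 2 between the ring oxygen and the alkoxy-bearing carbon is the most acidic one and can be zincated directly (zinc reagent 5) and cross-coupled.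

**2 from 1, and 4 from 3 (O–isopropyl bonds).** Both fragments come from commercial phenols by O-alkylation: pyromeconic acid 1, which already holds O3, and 4-bromocatechol 3.

## Roads not taken

**Alternative 1: biomimetic Claisen cyclisation.**
- Cut: the C4a–C8a bond of ring A at the stage of an acylphloroglucinol.
- Forward key step: the open-chain triketo ester A1 is treated with Mg(OMe)2 in methanol; the methylene between two ketones attacks the terminal ester and gives the aryl ketone A2.
- Merits: the two methoxy groups sit on carbons that become C6 and C8 and the three carbonyl groups become the three phenols. O7 therefore arrives free and already distinct from O6 and O8, with no selective demethylation. In this respect it is better than the chosen plan.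
- Weak points: A1 is a highly enolised polyketone with two α-methoxy centres. It must itself be assembled by several polyanion acylations, and it can also close by aldol condensation or by lactonisation to a pyranone. A2 is only ring A with a two-carbon side chain, so ring C and all of ring B still have to be added (aroylation and a Baker–Venkataraman-type closure) on a triphenol that needs partial protection.
- Comparison: the chosen plan has the whole carbon skeleton in hand at the key step, starts ring A from a stable commercial four-carbon unit, and pays with one selective demethylation.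

**Alternative 2: carbonylative three-component annulation.**
- Cut: the three bonds C4a–C4, C4–C3 and O1–C2 of ring C.
- Forward key step: the symmetric iodoresorcinol A3, carbon monoxide A4 and the arylacetylene A5 combine under PdCl2(PPh3)2 (divalent palladium) and a secondary amine to give flavone A6.
- Merits: it is the most convergent of the four roads and forms three bonds in one operation. The symmetry of A3 removes any question of which hydroxyl closes the ring, and O7 is carried as a benzyl ether, so the end game needs no selective demethylation. On convergence and end game it is better than the chosen plan.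
- Weak points: A6 has hydrogen on C3, so the 3-hydroxyl must be introduced afterwards by oxidation of an electron-rich flavone. A3 is a hexasubstituted, very electron-rich aryl iodide flanked by two hydroxyl groups; it is slow in oxidative addition, prone to lose iodine, and able to close to a five-membered aurone instead. A3 also needs its own multistep synthesis, which is the ring-A problem again.
- Comparison: the chosen plan has O3 present from the first step and creates the ring-A pattern instead of presupposing it.

**Alternative 3: carbene-catalysed closure of C3–C4.**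
- Cut: the C3–C4 bond of ring C.
- Forward key step: a triazolium-derived carbene with an amidine base converts the aldehyde of A7 into an acyl anion equivalent, which attacks the tethered methyl ester and gives flavonol A8 after enolisation.
- Merits: A8 has the correct oxidation level at C3 and all four ring-A oxygens already differentiated, so a single hydrogenolysis would finish the synthesis. That end game is cleaner than the chosen one.
- Weak points: acylation of a carbene-bound acyl anion by an unactivated ester is much less favourable than benzoin or Stetter reactions. The aldehyde is flanked by two ortho substituents and is strongly deactivated by five oxygen donors. The α-aryloxy arylacetate has an acidic C–H from which the phenoxide can be lost. A7 needs a fully substituted benzaldehyde with alternating protecting groups, built by a long linear sequence of aromatic substitutions.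
- Comparison: the chosen plan is shorter up to its key step and its key reaction type is established for aryl and alkenyl substituents.

Key step: step 6

Assumption: TMPZnCl·LiCl and TMPMgCl·LiCl are used as commercial THF solutions. Compounds 9, 10 and 12 are racemates, which is immaterial because their stereocentre ends as an aromatic carbon.

## Route

Step 1
Reactants: 1 3-hydroxy-4H-pyran-4-one (pyromeconic acid)
Product: 2 3-(propan-2-yloxy)-4H-pyran-4-one
Conditions: 2-bromopropane, K2CO3, DMF, 60 °C
Reagents that add atoms: 2-bromopropane, CC(C)Br
Why: Williamson O-alkylation of the acidic enolic hydroxyl group; the pyranone has no other nucleophilic site under carbonate conditions.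

Step 2
Reactants: 3 4-bromobenzene-1,2-diol (4-bromocatechol)
Product: 4 4-bromo-1,2-bis(propan-2-yloxy)benzene
Conditions: 2-bromopropane, K2CO3, DMF, 70 °C, argon
Reagents that add atoms: 2-bromopropane, CC(C)Br
Why: Twofold Williamson etherification of the catechol; exclusion of air prevents oxidation of the catecholate before it is alkylated.

Step 3
Reactants: 2 3-(propan-2-yloxy)-4H-pyran-4-one, 4 4-bromo-1,2-bis(propan-2-yloxy)benzene
Product: 6 2-[3,4-bis(propan-2-yloxy)phenyl]-3-(propan-2-yloxy)-4H-pyran-4-one, via the C2-zincated pyranone 5 (not isolated)
Conditions: TMPZnCl·LiCl, THF, 25 °C; then 4, Pd(OAc)2, SPhos, THF, 60 °C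
Reagents that add atoms: none
Why: Directed zincation removes the C2 hydrogen, which is acidified both by the ring oxygen and by the neighbouring isopropoxy group; Negishi cross-coupling follows, by oxidative addition of 4 to zerovalent palladium, transmetalation from 5 and reductive elimination.

Step 4
Reactants: 6 2-[3,4-bis(propan-2-yloxy)phenyl]-3-(propan-2-yloxy)-4H-pyran-4-one, 7 dimethyl squarate (3,4-dimethoxycyclobut-3-ene-1,2-dione)
Product: 9 4-{6-[3,4-bis(propan-2-yloxy)phenyl]-4-oxo-5-(propan-2-yloxy)-4H-pyran-2-yl}-4-hydroxy-2,3-dimethoxycyclobut-2-en-1-one (racemic), via the C6-magnesiated pyranone 8 (not isolated)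
Conditions: TMPMgCl·LiCl, THF, −40 °C; then added to 7, THF, −78 °C; aq. NH4Cl
Reagents that add atoms: none
Why: Deprotonative magnesiation at the only remaining C–H next to the ring oxygen, then 1,2-addition of the alkenyl Grignard reagent to one of the two equivalent, highly electrophilic carbonyl groups of the squarate (inverse addition to avoid double addition); the new stereocentre forms as a racemate and is removed in step 6.

Step 5
Reactants: 9 4-{6-[3,4-bis(propan-2-yloxy)phenyl]-4-oxo-5-(propan-2-yloxy)-4H-pyran-2-yl}-4-hydroxy-2,3-dimethoxycyclobut-2-en-1-one
Product: 10 4-{6-[3,4-bis(propan-2-yloxy)phenyl]-4-oxo-5-(propan-2-yloxy)-4H-pyran-2-yl}-2,3,4-trimethoxycyclobut-2-en-1-one (racemic)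
Conditions: MeI, Ag2O, MeCN, rt, dark
Reagents that add atoms: iodomethane, CI
Why: Silver-oxide-promoted O-methylation of the tertiary alcohol (Purdie methylation), the usual way of capping squarate adducts; it avoids both strong base, which could reverse the addition, and acid, which would rearrange the adduct to a cyclobutenedione.

Step 6
Reactants: 10 4-{6-[3,4-bis(propan-2-yloxy)phenyl]-4-oxo-5-(propan-2-yloxy)-4H-pyran-2-yl}-2,3,4-trimethoxycyclobut-2-en-1-one
Product: 13 2-[3,4-bis(propan-2-yloxy)phenyl]-5-hydroxy-6,7,8-trimethoxy-3-(propan-2-yloxy)-4H-chromen-4-one, via the (Z)-dienylketene 11 (not isolated), via the 4a-H dienone 12 (not isolated)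
Conditions: p-xylene (0.01 M, degassed), 138 °C, argon
Reagents that add atoms: none
Why: Heating breaks the C1–C4 bond of the cyclobutenone in a conrotatory four-electron electrocyclic opening; the methoxy donor on C4 rotates outward, so the pyranone ends up cis to the ketene in 11. The ketene carbon and the pyranone C5=C6 bond then undergo a disrotatory six-electron electrocyclisation, which forms C5–C4a (flavone numbering) and closes ring A as a six-membered carbocycle in dienone 12. The hydrogen left on C4a lies between two carbonyl groups and shifts to oxygen at once, so the sequence is pulled through by aromatisation to the phenol, which is the chelated 5-hydroxyl of 13. The closest known reaction type is the Moore rearrangement of 4-aryl- and 4-alkenyl-4-alkoxycyclobutenones to para-alkoxy phenols; the pyranone here plays the part of the alkenyl group. No stereocentre is formed, and the racemic centre of 10 becomes the aromatic C8. The step needs torquoselectivity, secured by the known outward preference of the C4 alkoxy group, and site selectivity, secured because the attachment carbon has only one carbon neighbour (the other is the ring oxygen). High dilution keeps the ketene from reacting with the phenol already formed. The three squarate oxygens become O6, O7 and O8 and the ketene oxygen becomes O5.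

Step 7
Reactants: 13 2-[3,4-bis(propan-2-yloxy)phenyl]-5-hydroxy-6,7,8-trimethoxy-3-(propan-2-yloxy)-4H-chromen-4-one
Product: 14 2-[3,4-bis(propan-2-yloxy)phenyl]-5,7-dihydroxy-6,8-dimethoxy-3-(propan-2-yloxy)-4H-chromen-4-one
Conditions: NaSEt, DMF, 100 °C; then aq. HCl
Reagents that add atoms: none
Why: Nucleophilic O-demethylation by thiolate (SN2 at the methyl carbon) should choose the 7-methoxy group, as in the para-selective demethylation of 3,4,5-trimethoxyaryl carbonyl compounds: its phenoxide alone is conjugated with the C4 carbonyl, it is the twisted middle one of three, and it is meta to the 5-phenoxide formed first. The secondary isopropyl ethers resist this substitution.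

Step 8
Reactants: 14 2-[3,4-bis(propan-2-yloxy)phenyl]-5,7-dihydroxy-6,8-dimethoxy-3-(propan-2-yloxy)-4H-chromen-4-one
Product: 15 2-(3,4-dihydroxyphenyl)-3,5,7-trihydroxy-6,8-dimethoxy-4H-chromen-4-one (3,5,7,3',4'-pentahydroxy-6,8-dimethoxyflavone)
Conditions: BCl3, CH2Cl2, −78 to 0 °C; then MeOH, aq. HCl
Reagents that add atoms: none
Why: Lewis-acid dealkylation of aryl isopropyl ethers by BCl3, which proceeds through ionisation of the secondary alkyl group and is much faster at low temperature than cleavage of aryl methyl ethers; the conditions are non-oxidative and the borate esters of the polyphenol are hydrolysed on work-up.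

## Compound list

1 | 3-hydroxy-4H-pyran-4-one (pyromeconic acid) | O=c1ccocc1O | starting material
2 | 3-(propan-2-yloxy)-4H-pyran-4-one | CC(C)Oc1coccc1=O | intermediate
3 | 4-bromobenzene-1,2-diol | Oc1ccc(Br)cc1O | starting material
4 | 4-bromo-1,2-bis(propan-2-yloxy)benzene | CC(C)Oc1ccc(Br)cc1OC(C)C | intermediate
5 | chlorido[4-oxo-3-(propan-2-yloxy)-4H-pyran-2-yl]zinc (LiCl complex, not isolated) | CC(C)Oc1c([Zn]Cl)occc1=O | intermediate
6 | 2-[3,4-bis(propan-2-yloxy)phenyl]-3-(propan-2-yloxy)-4H-pyran-4-one | CC(C)Oc1ccc(-c2occc(=O)c2OC(C)C)cc1OC(C)C | intermediate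
7 | dimethyl squarate (3,4-dimethoxycyclobut-3-ene-1,2-dione) | COC1=C(OC)C(=O)C1=O | starting material
8 | chlorido{6-[3,4-bis(propan-2-yloxy)phenyl]-4-oxo-5-(propan-2-yloxy)-4H-pyran-2-yl}magnesium (LiCl complex, not isolated) | CC(C)Oc1ccc(-c2oc([Mg]Cl)cc(=O)c2OC(C)C)cc1OC(C)C | intermediate
9 | 4-{6-[3,4-bis(propan-2-yloxy)phenyl]-4-oxo-5-(propan-2-yloxy)-4H-pyran-2-yl}-4-hydroxy-2,3-dimethoxycyclobut-2-en-1-one (racemic) | COC1=C(OC)C(O)(c2cc(=O)c(OC(C)C)c(-c3ccc(OC(C)C)c(OC(C)C)c3)o2)C1=O | intermediate
10 | 4-{6-[3,4-bis(propan-2-yloxy)phenyl]-4-oxo-5-(propan-2-yloxy)-4H-pyran-2-yl}-2,3,4-trimethoxycyclobut-2-en-1-one (racemic) | COC1=C(OC)C(OC)(c2cc(=O)c(OC(C)C)c(-c3ccc(OC(C)C)c(OC(C)C)c3)o2)C1=O | intermediate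
11 | (3Z)-4-{6-[3,4-bis(propan-2-yloxy)phenyl]-4-oxo-5-(propan-2-yloxy)-4H-pyran-2-yl}-2,3,4-trimethoxybuta-1,3-dien-1-one (not isolated) | COC(=C=O)/C(OC)=C(/OC)c1cc(=O)c(OC(C)C)c(-c2ccc(OC(C)C)c(OC(C)C)c2)o1 | intermediate
12 | 2-[3,4-bis(propan-2-yloxy)phenyl]-6,7,8-trimethoxy-3-(propan-2-yloxy)-4H-chromene-4,5(4aH)-dione (racemic, not isolated) | COC1=C(OC)C(=O)C2C(=O)C(OC(C)C)=C(c3ccc(OC(C)C)c(OC(C)C)c3)OC2=C1OC | intermediate
13 | 2-[3,4-bis(propan-2-yloxy)phenyl]-5-hydroxy-6,7,8-trimethoxy-3-(propan-2-yloxy)-4H-chromen-4-one | COc1c(OC)c(OC)c2oc(-c3ccc(OC(C)C)c(OC(C)C)c3)c(OC(C)C)c(=O)c2c1O | intermediate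
14 | 2-[3,4-bis(propan-2-yloxy)phenyl]-5,7-dihydroxy-6,8-dimethoxy-3-(propan-2-yloxy)-4H-chromen-4-one | COc1c(O)c(OC)c2oc(-c3ccc(OC(C)C)c(OC(C)C)c3)c(OC(C)C)c(=O)c2c1O | intermediate
15 | 2-(3,4-dihydroxyphenyl)-3,5,7-trihydroxy-6,8-dimethoxy-4H-chromen-4-one | COc1c(O)c(OC)c2oc(-c3ccc(O)c(O)c3)c(O)c(=O)c2c1O | target

## Step count and least certain steps

Total steps: 8. Longest linear sequence: 7 steps (1 → 2 → 6 → 9 → 10 → 13 → 14 → 15); step 2 is the side branch.

**Step 6 (key step).**
- Risk: the six-electron closure onto the electron-poor, partly aromatic pyranone double bond may be slow. The ketene would then be consumed by dimerisation or by acylating the phenol already formed, and prolonged heating of the polyoxygenated material would lead to decomposition.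
- Fallback: the ring expansion would be run one stage earlier on the free alcohol 9, the longest-established form of this rearrangement, in which the hydroxyl group is the outward-turning donor and the product is a hydroquinone. Heating 9 in toluene under argon should give 2-[3,4-bis(propan-2-yloxy)phenyl]-5,8-dihydroxy-6,7-dimethoxy-3-(propan-2-yloxy)-4H-chromen-4-one F1. Any 2-[3,4-bis(propan-2-yloxy)phenyl]-6,7-dimethoxy-3-(propan-2-yloxy)-4H-chromene-4,5,8-trione F2 formed on contact with air would be reduced back to F1 with Na2S2O4. K2CO3 and iodomethane in acetone would then methylate only the 8-hydroxyl, because the 5-hydroxyl is held in the hydrogen bond to the carbonyl. The fallback sets out from 9 and returns at 13.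

**Step 7.**
- Risk: loss of regioselectivity in the demethylation, with cleavage at O6 or O8 or of more than one methyl group, or reversible thiolate addition at C2 that erodes ring C.
- Fallback: O7 would be differentiated before ring A exists, where the methyl group to be removed is a vinylogous methyl ester and the other two are an enol ether and a tertiary alkyl ether. Compound 10 would be treated with LiI in ethyl acetate at 60 °C, the analogue of the halide cleavage of methyl esters, to give after mild acidification 4-{6-[3,4-bis(propan-2-yloxy)phenyl]-4-oxo-5-(propan-2-yloxy)-4H-pyran-2-yl}-3-hydroxy-2,4-dimethoxycyclobut-2-en-1-one F3. The anion of F3 is symmetric about the C2–C4 axis, so O-benzylation with benzyl bromide and Cs2CO3 in DMF can give only 3-(benzyloxy)-4-{6-[3,4-bis(propan-2-yloxy)phenyl]-4-oxo-5-(propan-2-yloxy)-4H-pyran-2-yl}-2,4-dimethoxycyclobut-2-en-1-one F4. Thermolysis of F4 as in step 6 would give 7-(benzyloxy)-2-[3,4-bis(propan-2-yloxy)phenyl]-5-hydroxy-6,8-dimethoxy-3-(propan-2-yloxy)-4H-chromen-4-one F5, and hydrogenolysis (H2, Pd/C) would remove the single benzyl group. The fallback sets out from 10 and returns at 14.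

**Step 4.**
- Risk: metalation at C5 (next to the carbonyl) instead of C6 if the base is steered by the carbonyl oxygen, ring opening or self-condensation of the magnesiated pyranone, and double addition to the squarate.
- Fallback: the metalation would be separated from the addition. Compound 6 would be zincated with TMPZnCl·LiCl, which gives a zinc reagent stable at room temperature, and quenched with iodine to give 2-[3,4-bis(propan-2-yloxy)phenyl]-6-iodo-3-(propan-2-yloxy)-4H-pyran-4-one F6. This can be purified and its regiochemistry checked. Iodine–magnesium exchange with iPrMgCl·LiCl at −78 °C would regenerate 8 under non-basic conditions, for immediate addition to 7. The fallback sets out from 6 and returns at 9.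

**Step 3.**
- Risk: competing zincation at C6, the less hindered position next to the ring oxygen, which would give the regioisomeric arylpyranone; or slow transmetalation of the electron-poor zinc reagent.
- Fallback: the position would be fixed by electrophilic substitution. Pyromeconic acid 1 would be brominated ortho to its enolic hydroxyl group (NBS, MeCN) to give 2-bromo-3-hydroxy-4H-pyran-4-one F7, and alkylated as in step 1 to give 2-bromo-3-(propan-2-yloxy)-4H-pyran-4-one F8. F8 would be coupled (Suzuki–Miyaura, Pd(PPh3)4, K2CO3, dioxane–water) with [3,4-bis(propan-2-yloxy)phenyl]boronic acid F9, made from 4 by bromine–lithium exchange with nBuLi and trapping with B(OiPr)3. The fallback sets out from 1 and 4 and returns at 6.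

**Step 8.**
- Risk: over-cleavage, namely loss of the 6-methoxy group assisted by boron bound to the flanking 5- and 7-oxygens, or incomplete cleavage of the 3-isopropyl ether.
- Fallback: the chelating phenols would be masked first. Acetylation of 14 (Ac2O, pyridine, DMAP) would give 2-[3,4-bis(propan-2-yloxy)phenyl]-6,8-dimethoxy-4-oxo-3-(propan-2-yloxy)-4H-chromene-5,7-diyl diacetate F10. BCl3 would then cleave the three isopropyl ethers without a neighbouring aryloxyboron group to give 2-(3,4-dihydroxyphenyl)-3-hydroxy-6,8-dimethoxy-4-oxo-4H-chromene-5,7-diyl diacetate F11, and K2CO3 in methanol under argon would remove the acetates. The fallback sets out from 14 and returns at 15.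

## Further compounds

F1 | step 6 | 2-[3,4-bis(propan-2-yloxy)phenyl]-5,8-dihydroxy-6,7-dimethoxy-3-(propan-2-yloxy)-4H-chromen-4-one | COc1c(OC)c(O)c2oc(-c3ccc(OC(C)C)c(OC(C)C)c3)c(OC(C)C)c(=O)c2c1O
F2 | step 6 | 2-[3,4-bis(propan-2-yloxy)phenyl]-6,7-dimethoxy-3-(propan-2-yloxy)-4H-chromene-4,5,8-trione | COC1=C(OC)C(=O)C2=C(C1=O)C(=O)C(OC(C)C)=C(c1ccc(OC(C)C)c(OC(C)C)c1)O2
F3 | step 7 | 4-{6-[3,4-bis(propan-2-yloxy)phenyl]-4-oxo-5-(propan-2-yloxy)-4H-pyran-2-yl}-3-hydroxy-2,4-dimethoxycyclobut-2-en-1-one (racemic) | COC1=C(O)C(OC)(c2cc(=O)c(OC(C)C)c(-c3ccc(OC(C)C)c(OC(C)C)c3)o2)C1=O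
F4 | step 7 | 3-(benzyloxy)-4-{6-[3,4-bis(propan-2-yloxy)phenyl]-4-oxo-5-(propan-2-yloxy)-4H-pyran-2-yl}-2,4-dimethoxycyclobut-2-en-1-one (racemic) | COC1=C(OCc2ccccc2)C(OC)(c2cc(=O)c(OC(C)C)c(-c3ccc(OC(C)C)c(OC(C)C)c3)o2)C1=O
F5 | step 7 | 7-(benzyloxy)-2-[3,4-bis(propan-2-yloxy)phenyl]-5-hydroxy-6,8-dimethoxy-3-(propan-2-yloxy)-4H-chromen-4-one | COc1c(OCc2ccccc2)c(OC)c2oc(-c3ccc(OC(C)C)c(OC(C)C)c3)c(OC(C)C)c(=O)c2c1O
F6 | step 4 | 2-[3,4-bis(propan-2-yloxy)phenyl]-6-iodo-3-(propan-2-yloxy)-4H-pyran-4-one | CC(C)Oc1ccc(-c2oc(I)cc(=O)c2OC(C)C)cc1OC(C)C
F7 | step 3 | 2-bromo-3-hydroxy-4H-pyran-4-one | O=c1ccoc(Br)c1O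
F8 | step 3 | 2-bromo-3-(propan-2-yloxy)-4H-pyran-4-one | CC(C)Oc1c(Br)occc1=O
F9 | step 3 | [3,4-bis(propan-2-yloxy)phenyl]boronic acid | CC(C)Oc1ccc(B(O)O)cc1OC(C)C
F10 | step 8 | 2-[3,4-bis(propan-2-yloxy)phenyl]-6,8-dimethoxy-4-oxo-3-(propan-2-yloxy)-4H-chromene-5,7-diyl diacetate | COc1c(OC(C)=O)c(OC)c2oc(-c3ccc(OC(C)C)c(OC(C)C)c3)c(OC(C)C)c(=O)c2c1OC(C)=O
F11 | step 8 | 2-(3,4-dihydroxyphenyl)-3-hydroxy-6,8-dimethoxy-4-oxo-4H-chromene-5,7-diyl diacetate | COc1c(OC(C)=O)c(OC)c2oc(-c3ccc(O)c(O)c3)c(O)c(=O)c2c1OC(C)=O
A1 | alternative 1 | methyl 8-(benzyloxy)-2,4-dimethoxy-3,5,7-trioxooctanoate | COC(=O)C(OC)C(=O)C(OC)C(=O)CC(=O)COCc1ccccc1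
A2 | alternative 1 | 2-(benzyloxy)-1-(2,4,6-trihydroxy-3,5-dimethoxyphenyl)ethan-1-one | COc1c(O)c(OC)c(O)c(C(=O)COCc2ccccc2)c1O
A3 | alternative 2 | 5-(benzyloxy)-2-iodo-4,6-dimethoxybenzene-1,3-diol | COc1c(O)c(I)c(O)c(OC)c1OCc1ccccc1
A4 | alternative 2 | carbon monoxide | [C-]#[O+]
A5 | alternative 2 | 1,2-bis(benzyloxy)-4-ethynylbenzene | C#Cc1ccc(OCc2ccccc2)c(OCc2ccccc2)c1
A6 | alternative 2 | 7-(benzyloxy)-2-[3,4-bis(benzyloxy)phenyl]-5-hydroxy-6,8-dimethoxy-4H-chromen-4-one | COc1c(OCc2ccccc2)c(OC)c2oc(-c3ccc(OCc4ccccc4)c(OCc4ccccc4)c3)cc(=O)c2c1O
A7 | alternative 3 | methyl 2-[3,4-bis(benzyloxy)phenyl]-2-[3,5-bis(benzyloxy)-2-formyl-4,6-dimethoxyphenoxy]acetate (racemic) | COC(=O)C(Oc1c(OC)c(OCc2ccccc2)c(OC)c(OCc2ccccc2)c1C=O)c1ccc(OCc2ccccc2)c(OCc2ccccc2)c1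
A8 | alternative 3 | 5,7-bis(benzyloxy)-2-[3,4-bis(benzyloxy)phenyl]-3-hydroxy-6,8-dimethoxy-4H-chromen-4-one | COc1c(OCc2ccccc2)c(OC)c2oc(-c3ccc(OCc4ccccc4)c(OCc4ccccc4)c3)c(O)c(=O)c2c1OCc1ccccc1
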